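**Retrosynthetic overview**
1. Enabling feature: ring B is the tetrahydrofuran (O1, C2H bearing lactone ring C, C3H2, C4H2, C5 bearing CH3 and the E-alkenyl chain). Its O1–C5 bond is a tertiary allylic ether bond (C5–CH=CH is an allyl unit), and its C3–C4 bond joins two unsubstituted CH2 groups.
2. Key disconnection: cutting both bonds at once opens ring B into a terminal oxirane (O1, C2, C3) and the CH2=C(CH3) end (C4, C5) of a 2-methyl-1,3-diene. In the forward direction, a redox- and atom-neutral formal (3+2) union, driven by an iodide/photoexcited-palladium radical–polar relay, joins the C7 and C15 halves in the last step.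
3. Epoxy lactone half, from geraniol: Sharpless epoxidation sets both stereocentres. Tosylation follows, then oxidative alkene cleavage with in-situ epoxy-acid lactonisation (inversion, ring C). Base then closes a temporary oxirane that is absent from the target and is consumed in the key step.
4. Triene half: ring A is bought as 3-bromofuran. The sequence is Kumada coupling, allylic oxidation, bromination, then hydrozirconation and palladium alkenyl–allyl coupling with 2-methylbut-1-en-3-yne.
5. Order of ring formation: A (bought), C (step 7), temporary oxirane (step 8), B (step 9).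

Key step: step 9

Assumption (remark on the chemistry): no model predicts with certainty which BINAP antipode favours the 5R quaternary centre on this allyl system, so the antipode is not assigned in advance, and the first run shows which is the matched ligand.

**Step 1**
Reactants: 1 5-bromo-2-methylpent-2-ene; 2 3-bromofuran
Product: 4 perillene (3-(4-methylpent-3-en-1-yl)furan), via Grignard reagent 3 (not isolated)
Conditions: 1, Mg, Et2O, reflux; then 2, Ni(dppp)Cl2 (2 mol %), Et2O, 0 °C to reflux
Reagents that add atoms: none
Why: Kumada coupling, in which the nickel–diphosphine catalyst inserts into the C3–Br bond of the furan and couples it with the primary homoallylic Grignard reagent faster than β-hydride loss, a reaction type established for 3-bromofuran; no stereocentre is formed.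

**Step 2**
Reactants: 4 perillene
Product: 5 (E)-5-(furan-3-yl)-2-methylpent-2-en-1-ol
Conditions: SeO2 (20 mol %), t-BuOOH (2 equiv), salicylic acid (10 mol %), CH2Cl2, 0 °C to rt
Reagents that add atoms: tert-butyl hydroperoxide CC(C)(C)OO (terminal source of the new O); selenium dioxide O=[Se]=O (catalytic carrier that hands the O over)
Why: Riley allylic oxidation (ene reaction, then [2,3]-sigmatropic shift) of a gem-dimethyl trisubstituted alkene takes place at the methyl group trans to the chain, so it should give the E allylic alcohol, and this reaction type is in use on 3-alkylfuran terpenoids.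

**Step 3**
Reactants: 5 (E)-5-(furan-3-yl)-2-methylpent-2-en-1-ol
Product: 6 3-[(E)-5-bromo-4-methylpent-3-en-1-yl]furan
Conditions: CBr4, PPh3, CH2Cl2, −20 to 0 °C
Reagents that add atoms: tetrabromomethane BrC(Br)(Br)Br
Why: Appel reaction, in which bromide displaces the alkoxyphosphonium group by SN2 at the primary allylic carbon under neutral conditions, which keeps the E geometry and spares the acid-sensitive furan.

**Step 4**
Reactants: 7 2-methylbut-1-en-3-yne; 6 3-[(E)-5-bromo-4-methylpent-3-en-1-yl]furan
Product: 9 3-[(3E,6E)-4,8-dimethylnona-3,6,8-trien-1-yl]furan, via dienylzirconocene chloride 8 (not isolated)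
Conditions: 7 (1.3 equiv), Cp2Zr(H)Cl (1.2 equiv), THF, 0 °C to rt; then 6, Pd(PPh3)4 (5 mol %), THF, rt
Reagents that add atoms: none
Why: Hydrozirconation adds Zr–H syn and terminally to the alkyne (the 1,1-disubstituted alkene reacts more slowly), and the known palladium-catalysed alkenyl–allyl cross-coupling joins the E-dienylzirconocene to the unsubstituted terminus of the π-allyl unit with retention of both alkene geometries.

**Step 5**
Reactants: 10 geraniol
Product: 11 [(2R,3R)-3-methyl-3-(4-methylpent-3-en-1-yl)oxiran-2-yl]methanol
Conditions: Ti(OiPr)4 (5 mol %), D-(−)-diisopropyl tartrate (7 mol %), t-BuOOH (decane), 4 Å MS, CH2Cl2, −20 °C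
Reagents that add atoms: tert-butyl hydroperoxide CC(C)(C)OO
Why: Sharpless asymmetric epoxidation, in which the titanium–D-(−)-tartrate complex binds the allylic alcohol, leaves the remote alkene untouched and delivers oxygen to the face that gives the (2R,3R)-epoxide, which fixes both stereocentres of the later carbinol/ring C pair.

**Step 6**
Reactants: 11 (2R,3R)-epoxygeraniol
Product: 12 [(2R,3R)-3-methyl-3-(4-methylpent-3-en-1-yl)oxiran-2-yl]methyl 4-methylbenzenesulfonate
Conditions: TsCl, Et3N, DMAP (cat.), CH2Cl2, 0 °C
Reagents that add atoms: 4-toluenesulfonyl chloride Cc1ccc(cc1)S(=O)(=O)Cl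
Why: Standard sulfonylation of a primary alcohol, in which the tosylate shields the alcohol from the next oxidation, lowers the acid lability of the oxirane and serves later as leaving group, with no stereocentre touched.

**Step 7**
Reactants: 12 epoxygeranyl tosylate
Product: 14 (R)-2-hydroxy-2-[(S)-2-methyl-5-oxotetrahydrofuran-2-yl]ethyl 4-methylbenzenesulfonate, via epoxy acid 13 (not isolated)
Conditions: RuCl3·xH2O (3 mol %), NaIO4 (4 equiv), EtOAc/MeCN/H2O, 0 °C to rt; crude 13, then CSA (10 mol %), CH2Cl2, rt
Reagents that add atoms: sodium periodate [Na+].[O-]I(=O)(=O)=O (both new O atoms, relayed through RuO4)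
Why: RuO4 oxidative cleavage of the trisubstituted alkene gives acid 13, whose carboxyl group opens the oxirane 5-exo-tet at the tertiary carbon with inversion (acid-catalysed epoxy-acid lactonisation), so the ring C carbon becomes S while the carbinol carbon keeps its C–O bond and its R configuration.

**Step 8**
Reactants: 14 hydroxy lactone tosylate
Product: 15 (S)-5-methyl-5-[(R)-oxiran-2-yl]dihydrofuran-2(3H)-one
Conditions: NaH (1.05 equiv), THF, 0 °C
Reagents that add atoms: none
Why: Intramolecular Williamson reaction (3-exo-tet), in which the secondary alkoxide displaces the neighbouring primary tosylate without breaking any bond to a stereocentre, so both configurations are kept.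

**Step 9**
Reactants: 15 (S)-5-methyl-5-[(R)-oxiran-2-yl]dihydrofuran-2(3H)-one; 9 3-[(3E,6E)-4,8-dimethylnona-3,6,8-trien-1-yl]furan
Product: 17 target (S)-5-{(2R,5R)-5-[(1E,4E)-7-(furan-3-yl)-4-methylhepta-1,4-dien-1-yl]-5-methyltetrahydrofuran-2-yl}-5-methyldihydrofuran-2(3H)-one, via iodohydrin 16 (not isolated)
Conditions: 15 (1.5 equiv), 9 (1.0 equiv), Pd(OAc)2 (5 mol %), BINAP (7.5 mol %, the single enantiomer that gives 5R in ring B), 2,4,6-collidinium iodide (20 mol %), DMA (0.2 M), 450 nm LEDs, 25 °C, argon
Reagents that add atoms: none
Why: Proposed new method: collidinium iodide opens the oxirane of 15 by SN2 attack at its CH2 group to iodohydrin 16, photoexcited zerovalent palladium abstracts the iodine atom, the primary β-hydroxyalkyl radical adds to the unsubstituted CH2 terminus of the diene of 9 (C3–C4 bond of ring B), the allyl radical recombines with monovalent palladium to a π-allyl complex of divalent palladium, and the hydroxyl group attacks its tertiary terminus anti to the metal (O1–C5 bond) while collidine takes the proton, so that zerovalent palladium and collidinium iodide both return and no atom is lost. The closest known reaction types are the visible-light palladium-catalysed radical–polar crossover 1,2-carbofunctionalisation of 1,3-dienes with alkyl halides, the Larock-type heteroannulation of 1,3-dienes, the iodide-cocatalysed terminal opening of epoxides in cross-electrophile coupling and the palladium-catalysed cyclisation of hydroxy allylic carbonates to 2-methyl-2-vinyltetrahydrofurans; new is their merger, with an epoxide as three-atom C–C–O partner. Ring B closes in the 5-exo mode at the allyl terminus, favoured over 7-endo attack at the far terminus, and the s-trans E-diene gives the syn-configured allyl unit, so the alkene left outside the ring should be E. C2 of ring B is the carbinol carbon of 15, whose C–O bond is never broken, and the new quaternary centre C5 is controlled by the chiral BINAP pocket, which selects between the two diastereomeric π-allyl complexes that interconvert through reversible light-driven Pd–C homolysis (Curtin–Hammett situation), because the resident 1,4-related centre alone offers little bias. The step needs radical addition at the diene only, which the substrate secures because the conjugated CH2 terminus is the one fast acceptor that leads to a stabilised allyl radical, whereas the isolated trisubstituted alkene and ring A are slow acceptors; it also needs a C3 synthon that keeps its β-oxygen, which a radical does and a carbanion would not. The collidine buffer is too weak a base to re-close 16 and too weak an acid to ionise the tertiary allylic ether of 17 or to harm ring A.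

**Compound list**
1 | 5-bromo-2-methylpent-2-ene | CC(C)=CCCBr | starting material
2 | 3-bromofuran | Brc1ccoc1 | starting material
3 | (4-methylpent-3-en-1-yl)magnesium bromide | CC(C)=CCC[Mg]Br | intermediate
4 | perillene, 3-(4-methylpent-3-en-1-yl)furan | CC(C)=CCCc1ccoc1 | intermediate
5 | (E)-5-(furan-3-yl)-2-methylpent-2-en-1-ol | OC/C(C)=C/CCc1ccoc1 | intermediate
6 | 3-[(E)-5-bromo-4-methylpent-3-en-1-yl]furan | BrC/C(C)=C/CCc1ccoc1 | intermediate
7 | 2-methylbut-1-en-3-yne | C=C(C)C#C | starting material
8 | chlorobis(cyclopentadienyl)[(E)-3-methylbuta-1,3-dien-1-yl]zirconium | C=C(C)/C=C/[Zr+2]Cl.c1cc[cH-]c1.c1cc[cH-]c1 | intermediate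
9 | 3-[(3E,6E)-4,8-dimethylnona-3,6,8-trien-1-yl]furan | C=C(C)/C=C/C/C(C)=C/CCc1ccoc1 | intermediate
10 | geraniol | CC(C)=CCC/C(C)=C/CO | starting material
11 | [(2R,3R)-3-methyl-3-(4-methylpent-3-en-1-yl)oxiran-2-yl]methanol | OC[C@H]1O[C@]1(C)CCC=C(C)C | intermediate
12 | [(2R,3R)-3-methyl-3-(4-methylpent-3-en-1-yl)oxiran-2-yl]methyl 4-methylbenzenesulfonate | Cc1ccc(cc1)S(=O)(=O)OC[C@H]1O[C@]1(C)CCC=C(C)C | intermediate
13 | 3-[(2R,3R)-2-methyl-3-(tosyloxymethyl)oxiran-2-yl]propanoic acid | Cc1ccc(cc1)S(=O)(=O)OC[C@H]1O[C@]1(C)CCC(=O)O | intermediate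
14 | (R)-2-hydroxy-2-[(S)-2-methyl-5-oxotetrahydrofuran-2-yl]ethyl 4-methylbenzenesulfonate | Cc1ccc(cc1)S(=O)(=O)OC[C@H]([C@]2(C)CCC(=O)O2)O | intermediate
15 | (S)-5-methyl-5-[(R)-oxiran-2-yl]dihydrofuran-2(3H)-one | C1[C@H]([C@]2(C)CCC(=O)O2)O1 | intermediate
16 | (S)-5-[(S)-1-hydroxy-2-iodoethyl]-5-methyldihydrofuran-2(3H)-one | IC[C@H]([C@]2(C)CCC(=O)O2)O | intermediate
17 | (S)-5-{(2R,5R)-5-[(1E,4E)-7-(furan-3-yl)-4-methylhepta-1,4-dien-1-yl]-5-methyltetrahydrofuran-2-yl}-5-methyldihydrofuran-2(3H)-one | C/C(=C\CCc1ccoc1)C/C=C/[C@@]1(C)CC[C@H]([C@]2(C)CCC(=O)O2)O1 | target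

**Step count**
Total steps: 9. Longest linear sequence: 5 steps (steps 1–4 then 9, or steps 5–8 then 9).

**Steps most likely to fail**

1. **Step 9.**
   - What may go wrong:
     - The primary radical is captured by monovalent palladium and loses β-hydride or β-hydroxide before it meets the diene.
     - The π-allyl complex loses a proton (Heck-type triene formation) instead of being attacked by the hindered secondary hydroxyl.
     - Facial selectivity at the quaternary carbon is poor.
   - Fallback, using known reaction types only, sets out from 15 and comes back at 17. Ring B is closed by C–O formation onto a 1,1-disubstituted alkene, and the side chain is attached afterwards. LiI/AcOH in THF opens 15 to 16, now isolated. Keck radical allylation with tributyl(2-methylallyl)stannane and AIBN (benzene, 80 °C) gives (S)-5-[(R)-1-hydroxy-4-methylpent-4-en-1-yl]-5-methyldihydrofuran-2(3H)-one F1. Mukaiyama aerobic oxidative cyclisation (Co(modp)2, modp = 1-morpholinocarbamoyl-4,4-dimethylpentane-1,3-dionate, O2, t-BuOOH, i-PrOH, 55 °C) closes ring B with the 2,5-trans preference typical of that reaction. It gives (S)-5-[(2R,5R)-5-(hydroxymethyl)-5-methyltetrahydrofuran-2-yl]-5-methyldihydrofuran-2(3H)-one F2. Dess–Martin oxidation gives (2R,5R)-2-methyl-5-[(S)-2-methyl-5-oxotetrahydrofuran-2-yl]tetrahydrofuran-2-carbaldehyde F3. Ohira–Bestmann homologation (K2CO3, MeOH) gives (S)-5-[(2R,5R)-5-ethynyl-5-methyltetrahydrofuran-2-yl]-5-methyldihydrofuran-2(3H)-one F4. Hydrozirconation with Cp2Zr(H)Cl gives the E-alkenylzirconocene chloride F5, which is coupled in the same flask with bromide 6 under Pd(PPh3)4, as in step 4, to reach 17.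

2. **Step 2.**
   - What may go wrong:
     - The electron-rich furan is degraded oxidatively.
     - The alcohol is over-oxidised to the enal.
     - Oxidation competes at the allylic CH2 group.
   - Fallback sets out from 2 and comes back at 5. It replaces steps 1 and 2, and builds the E alkene by olefination instead of C–H oxidation. Bromine–lithium exchange of 2 (n-BuLi, THF, −78 °C) gives furan-3-yllithium F6. BF3·OEt2-assisted opening of oxetane then gives 3-(furan-3-yl)propan-1-ol F7. Parikh–Doering oxidation gives 3-(furan-3-yl)propanal F8. Wittig reaction with the stabilised ylide Ph3P=C(CH3)CO2Et gives ethyl (E)-5-(furan-3-yl)-2-methylpent-2-enoate F9. DIBAL-H (CH2Cl2, −78 °C) reduces it to 5.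

3. **Step 7.**
   - What may go wrong:
     - The oxirane is opened hydrolytically in the acidic aqueous periodate medium before the carboxyl group exists, and glycol cleavage follows.
     - Some 6-endo opening occurs.
   - Fallback sets out from 12 and comes back at 14. The one-pot cascade is given up, and cleavage, oxidation and ring closure become three separate events, with the alkene cut in the absence of water and acid. Ozonolysis (O3, CH2Cl2, −78 °C, then Me2S) gives [(2R,3R)-3-methyl-3-(3-oxopropyl)oxiran-2-yl]methyl 4-methylbenzenesulfonate F10. Buffered Pinnick oxidation (NaClO2, NaH2PO4, 2-methylbut-2-ene) gives 13, now isolated. CSA in dry CH2Cl2 lactonises it to 14.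

**Further compounds**
F1 | step 9 | (S)-5-[(R)-1-hydroxy-4-methylpent-4-en-1-yl]-5-methyldihydrofuran-2(3H)-one | C=C(C)CC[C@H]([C@]1(C)CCC(=O)O1)O
F2 | step 9 | (S)-5-[(2R,5R)-5-(hydroxymethyl)-5-methyltetrahydrofuran-2-yl]-5-methyldihydrofuran-2(3H)-one | OC[C@@]1(C)CC[C@H]([C@]2(C)CCC(=O)O2)O1
F3 | step 9 | (2R,5R)-2-methyl-5-[(S)-2-methyl-5-oxotetrahydrofuran-2-yl]tetrahydrofuran-2-carbaldehyde | O=C[C@@]1(C)CC[C@H]([C@]2(C)CCC(=O)O2)O1
F4 | step 9 | (S)-5-[(2R,5R)-5-ethynyl-5-methyltetrahydrofuran-2-yl]-5-methyldihydrofuran-2(3H)-one | C#C[C@@]1(C)CC[C@H]([C@]2(C)CCC(=O)O2)O1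
F5 | step 9 | E-alkenylzirconocene chloride from F4 | Cl[Zr+2]/C=C/[C@@]1(C)CC[C@H]([C@]2(C)CCC(=O)O2)O1.c1cc[cH-]c1.c1cc[cH-]c1
F6 | step 2 | furan-3-yllithium | [Li]c1ccoc1
F7 | step 2 | 3-(furan-3-yl)propan-1-ol | OCCCc1ccoc1
F8 | step 2 | 3-(furan-3-yl)propanal | O=CCCc1ccoc1
F9 | step 2 | ethyl (E)-5-(furan-3-yl)-2-methylpent-2-enoate | CCOC(=O)/C(C)=C/CCc1ccoc1
F10 | step 7 | [(2R,3R)-3-methyl-3-(3-oxopropyl)oxiran-2-yl]methyl 4-methylbenzenesulfonate | Cc1ccc(cc1)S(=O)(=O)OC[C@H]1O[C@]1(C)CCC=O
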